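The meeting opened on a ratio: of the Q charged, how much ends as E against how much does not.

| flask | Q | G | J | remark | time |
|---|---|---|---|---|---|
| larch | 0.070 M | 0.075 M | 0.025 M | run made earlier |  |
| alder | 0.11 M | 0.075 M | 0.025 M | run made earlier |  |
| flask | 0.050 M | 0.0750 M | 0.0250 M |  | 8.0 min |

| run | time / min | Z / % | E / % |
|---|---|---|---|
| larch | 1.33 | 0 | 66.9 |
| larch | 2.50 | 0 | 69.7 |
| larch | 4.00 | 0.2 | 69.8 |
| larch | 5.00 | 1.7 | 70.7 |
| larch | 6.00 | 3.1 | 72.2 |
| alder | 1.33 | 0 | 76.8 |
| alder | 2.50 | 0.1 | 77.4 |
| alder | 4.00 | 0.9 | 78.4 |
| alder | 5.00 | 2.0 | 78.4 |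
| alder | 6.00 | 0 | 79.7 |

(readings scatter by 1 percentage point)

1. amount of Z in the flask at 8.0 min, in percent of the Q charged
2. amount of E in the flask at 8.0 min, in percent of the Q charged

- in percentages every species weighs as the Q in it: one E counts as two
- steps that have been proposed: D + G -> J + X; L + G -> J + D; X + G -> J + Z; 2 Q -> E; Q + G -> J + L

Minutes. I pointed out that two proposed steps take Q: two Q to E, and Q + G to J + L. If they run as written, the rate of the first over the second goes as [Q]/[G]. So at a fixed charge of G, the ratio of not-E to E should fall inversely with the charged [Q].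

I took the mean E of the last four readings: 70.6% in larch and 78.5% in alder. The charged [Q] times not-E over E then gives 0.0292 M for larch and 0.0302 M for alder. I proposed their mean, 0.0297 M, as the split concentration, the charged [Q] at which E and the rest would share equally at this [G], a selectivity factor of a kind. For the flask, charged [Q] over charged [Q] plus this figure gave me 62.8% of E.

The forecast's maker put E at 67% and Z at 8%, arguing that “E then creeps up about 1 point per minute”. That stands 4.2 percentage points above my figure. The meeting left open whether E still climbs after the early readings, so that is the thing to watch.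

The flask gives 65.0% of E and 3.49% of Z at 8.0 min. With the other charges and the time held, E has moved 5 points from that value at 0.0393 M or 0.0648 M of Q, and likewise at 0.0577 M or 0.0955 M of G, so a repeat of this flask whose E lies that far off calls for a check of the Q charged and of the G charged. Read back, this E gives a split concentration of 0.0269 M, below the 0.0297 M from the earlier runs.

    D + G → J + X (k = 0.0220 M⁻¹ s⁻¹)
    L + G → J + D (k = 0.0950 M⁻¹ s⁻¹)
    X + G → J + Z (k = 0.100 M⁻¹ s⁻¹)
    2 Q → E (k = 0.380 M⁻¹ s⁻¹)
    Q + G → J + L (k = 0.110 M⁻¹ s⁻¹)

With 0.030 M of Q and G as in the flask, 0.0269 M gives 52.7% of E. The computed neighbour gives 54.1%.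

The numbers in the tables come from a simulation for substances that don't exist; the scatter is artificial.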